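**Retrosynthetic overview**
1. Target ⇐ acetate removal and hydrogenolysis of a hexabenzyl diacetate. The interflavan C4–C6 bond ⇐ a 4-flavanyl cation (from a 4-phenylthio flavan) plus ring D of a protected all-cis flavan-3,4-diol.
2. All-cis diol ⇐ Woodward cis-hydroxylation of the (2S)-flav-3-ene ⇐ sulfoxide elimination of the same 4-phenylthio flavan, so one monomer supplies both halves.
3. Monomer pyran ring ⇐ Mitsunobu C2–O closure (inversion) of a 1,3-diaryl-3-(phenylthio)propan-1-ol.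
4. Key C3–C4 bond ⇐ an α-thio benzylic carbanion (C4 as a d1 donor, reversed polarity) opening (S)-4-benzyloxystyrene oxide.
5. Ring order: the pyran ring is closed once at the monomer stage; one portion is then oxygenated to the lower unit, the other is ionised as the upper unit, and the two are joined last.

Assumption: the SMILES defines the upper unit as (2S,4S), 2,4-trans, and the lower unit as (2R,3R,4R), all-cis, linked 4→6; the thio-flavan monomer is made once and divided between two steps.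

**Step 1**
Reactants: 1 2,3,4-trihydroxybenzaldehyde
Product: 2 3,4-bis(benzyloxy)-2-hydroxybenzaldehyde
Conditions: BnBr (2.1 equiv), K2CO3 (2.2 equiv), DMF, 25 °C
Reagents that add atoms: benzyl bromide, BrCc1ccccc1
Why: Williamson etherification in which the 4-OH and 3-OH alkylate while the 2-OH, held in a hydrogen bond to the formyl group and the least nucleophilic phenoxide, stays free.

**Step 2**
Reactants: 2 3,4-bis(benzyloxy)-2-hydroxybenzaldehyde
Product: 3 2,3-bis(benzyloxy)-6-[(phenylsulfanyl)methyl]phenol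
Conditions: PhSH (1.1 equiv), Et3SiH (1.3 equiv), CF3CO2H, CH2Cl2, 0 °C
Reagents that add atoms: thiophenol, Sc1ccccc1
Why: Reductive thioetherification (ionic hydrogenation): acid and PhSH turn the electron-rich aldehyde into a thionium/ortho-quinone-methide species that Et3SiH reduces, giving the benzyl sulfide whose benzylic carbon becomes C4.

**Step 3**
Reactants: 4 2-bromo-1-[4-(benzyloxy)phenyl]ethan-1-one
Product: 6 (S)-2-[4-(benzyloxy)phenyl]oxirane, via (S)-bromohydrin 5 (not isolated)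
Conditions: (S)-2-methyl-CBS-oxazaborolidine [(3aS)-1-methyl-3,3-diphenyltetrahydro-1H,3H-pyrrolo[1,2-c][1,3,2]oxazaborole] (10 mol %), BH3·SMe2 (0.7 equiv), THF, 0 °C; then 2 M NaOH, 25 °C
Reagents that add atoms: none
Why: Corey–Bakshi–Shibata reduction sets the carbinol centre as S (aryl as the large group, CH2Br as the small one) and intramolecular Williamson closure gives the S epoxide without touching that centre.

**Step 4**
Reactants: 3 2,3-bis(benzyloxy)-6-[(phenylsulfanyl)methyl]phenol; 6 (S)-2-[4-(benzyloxy)phenyl]oxirane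
Product: 8 (1R)-1-[4-(benzyloxy)phenyl]-3-[3,4-bis(benzyloxy)-2-hydroxyphenyl]-3-(phenylsulfanyl)propan-1-ol (about 1:1 at C3), via C,O-dilithio sulfide 7 (not isolated)
Conditions: n-BuLi (2.2 equiv), THF, −78 to −30 °C; then 6 (1.1 equiv), DMPU, −78 to −10 °C; H2O
Reagents that add atoms: none
Why: Umpolung alkylation in which the α-thio benzylic carbanion (a d1 donor standing for the normally electrophilic C4) opens the epoxide by SN2 at its CH2 carbon, joining two carbons that are both electrophilic in normal polarity; the epoxide stereocentre is untouched (S epoxide becomes the 1R alcohol only through a priority change) and the C–S centre needs no control because it is later ionised or eliminated.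

**Step 5**
Reactants: 8 (1R)-1-[4-(benzyloxy)phenyl]-3-[3,4-bis(benzyloxy)-2-hydroxyphenyl]-3-(phenylsulfanyl)propan-1-ol
Product: 9 (2S)-7,8-bis(benzyloxy)-2-[4-(benzyloxy)phenyl]-4-(phenylsulfanyl)chromane (both C4 epimers)
Conditions: PPh3 (1.3 equiv), DIAD (1.3 equiv), toluene, −20 to 0 °C
Reagents that add atoms: none
Why: Intramolecular Mitsunobu etherification in which the phenol displaces the activated benzylic alcohol with inversion, turning 1R into 2S (aryl on the alpha face), run cold in a non-polar solvent to suppress SN1 leakage at the p-alkoxybenzylic carbon.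

**Step 6** (on one portion of 9)
Reactants: 9 (2S)-7,8-bis(benzyloxy)-2-[4-(benzyloxy)phenyl]-4-(phenylsulfanyl)chromane
Product: 11 (2S)-7,8-bis(benzyloxy)-2-[4-(benzyloxy)phenyl]-2H-chromene, via 4-phenylsulfinyl flavan 10 (not isolated)
Conditions: mCPBA (3-chloroperoxybenzoic acid, 1.0 equiv), CH2Cl2, −78 °C; then NaHCO3, toluene, 80 °C, 1 h
Reagents that add atoms: none
Why: Sulfide oxidation followed by thermal syn (Ei) sulfoxide elimination; only C3 carries beta hydrogens, so both C4 epimers give the same flav-3-ene, and C2 is untouched because the brief heating should stay well below the onset of electrocyclic ring opening of a 2H-chromene.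

**Step 7**
Reactants: 11 (2S)-7,8-bis(benzyloxy)-2-[4-(benzyloxy)phenyl]-2H-chromene
Product: 14 (2R,3S,4R)-7,8-bis(benzyloxy)-2-[4-(benzyloxy)phenyl]chromane-3,4-diyl diacetate (all-cis), via trans iodo acetate 12 (not isolated), via cis hydroxy acetate 13 (not isolated)
Conditions: I2 (1.05 equiv), AgOAc (2.3 equiv), AcOH, 20 °C, dark; then H2O (1.2 equiv), 50 °C; then Ac2O, pyridine, DMAP (cat.), 25 °C
Reagents that add atoms: silver acetate, CC(=O)[O-].[Ag+]; water, O; acetic anhydride, CC(=O)OC(C)=O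
Why: Woodward cis-hydroxylation: iodine adds to C3 anti to the 2-aryl group, acetate adds to benzylic C4, the 4-acetoxy group then displaces iodide at C3 with inversion to a cis-fused acetoxonium ion that water opens, so both oxygens end syn to the 2-aryl group (2,3-cis-3,4-cis, the face OsO4 does not reach), and acetylation gives the diacetate.

**Step 8** (second portion of 9)
Reactants: 9 (2S)-7,8-bis(benzyloxy)-2-[4-(benzyloxy)phenyl]-4-(phenylsulfanyl)chromane; 14 (2R,3S,4R)-7,8-bis(benzyloxy)-2-[4-(benzyloxy)phenyl]chromane-3,4-diyl diacetate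
Product: 15 (2R,3S,4R)-7,8-bis(benzyloxy)-2-[4-(benzyloxy)phenyl]-6-{(2S,4R)-7,8-bis(benzyloxy)-2-[4-(benzyloxy)phenyl]chroman-4-yl}chromane-3,4-diyl diacetate
Conditions: AgOTf (silver trifluoromethanesulfonate, 1.3 equiv), 2,6-di-tert-butyl-4-methylpyridine (1.5 equiv), 4 Å MS, CH2Cl2, −45 to −20 °C; 14 (3 equiv), 9 added over 2 h; Et3N
Reagents that add atoms: none
Why: Silver-promoted (thiophilic) Friedel–Crafts alkylation in which the 4-flavanyl cation is attacked by C6 of ring D (ortho to 7-OBn, para to the ring oxygen) axially on the face anti to the 2-aryl group, giving the 2,4-trans 4→6 linkage (the upper C4 is 4R here only because the benzyl ethers change the priorities); excess 14 and slow addition of 9 suppress self-condensation, and the minor 2,4-cis isomer is removed by chromatography.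

**Step 9**
Reactants: 15 (2R,3S,4R)-7,8-bis(benzyloxy)-2-[4-(benzyloxy)phenyl]-6-{(2S,4R)-7,8-bis(benzyloxy)-2-[4-(benzyloxy)phenyl]chroman-4-yl}chromane-3,4-diyl diacetate
Product: 17 (2R,3R,4R)-6-[(2S,4S)-7,8-dihydroxy-2-(4-hydroxyphenyl)chroman-4-yl]-2-(4-hydroxyphenyl)chromane-3,4,7,8-tetrol, via hexabenzyl diol 16 (not isolated)
Conditions: K2CO3 (0.2 equiv), MeOH/THF, 0 to 20 °C; AcOH (0.4 equiv); then H2 (1 atm), Pd(OH)2 on carbon, 20 °C
Reagents that add atoms: none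
Why: Zemplén-type methanolysis of both acetates followed by hydrogenolysis of six aryl benzyl ethers, neither touching a stereocentre; the benzylic C4–OH is cleaved much more slowly than O-benzyl groups under neutral conditions, so the reaction is stopped at six equivalents of H2.

**Compound list**
1 | 2,3,4-trihydroxybenzaldehyde | O=Cc1ccc(O)c(O)c1O | starting material
2 | 3,4-bis(benzyloxy)-2-hydroxybenzaldehyde | O=Cc1ccc(OCc2ccccc2)c(OCc2ccccc2)c1O | intermediate
3 | 2,3-bis(benzyloxy)-6-[(phenylsulfanyl)methyl]phenol | Oc1c(CSc2ccccc2)ccc(OCc2ccccc2)c1OCc1ccccc1 | intermediate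
4 | 2-bromo-1-[4-(benzyloxy)phenyl]ethan-1-one | O=C(CBr)c1ccc(OCc2ccccc2)cc1 | starting material
5 | (S)-2-bromo-1-[4-(benzyloxy)phenyl]ethan-1-ol | O[C@H](CBr)c1ccc(OCc2ccccc2)cc1 | intermediate
6 | (S)-2-[4-(benzyloxy)phenyl]oxirane | C1O[C@H]1c1ccc(OCc2ccccc2)cc1 | intermediate
7 | C,O-dilithio derivative of 3 (lithium phenoxide, benzylic α-thio carbanion) | [Li]Oc1c(C([Li])Sc2ccccc2)ccc(OCc2ccccc2)c1OCc1ccccc1 | intermediate
8 | (1R)-1-[4-(benzyloxy)phenyl]-3-[3,4-bis(benzyloxy)-2-hydroxyphenyl]-3-(phenylsulfanyl)propan-1-ol, C3 epimers | O[C@@H](c1ccc(OCc2ccccc2)cc1)CC(Sc1ccccc1)c1ccc(OCc2ccccc2)c(OCc2ccccc2)c1O | intermediate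
9 | (2S)-7,8-bis(benzyloxy)-2-[4-(benzyloxy)phenyl]-4-(phenylsulfanyl)chromane, C4 epimers | c1cc2c(c(OCc3ccccc3)c1OCc1ccccc1)O[C@H](c1ccc(OCc3ccccc3)cc1)CC2Sc1ccccc1 | intermediate
10 | (2S)-7,8-bis(benzyloxy)-2-[4-(benzyloxy)phenyl]-4-(phenylsulfinyl)chromane, isomer mixture | c1cc2c(c(OCc3ccccc3)c1OCc1ccccc1)O[C@H](c1ccc(OCc3ccccc3)cc1)CC2S(=O)c1ccccc1 | intermediate
11 | (2S)-7,8-bis(benzyloxy)-2-[4-(benzyloxy)phenyl]-2H-chromene | c1cc2c(c(OCc3ccccc3)c1OCc1ccccc1)O[C@H](c1ccc(OCc3ccccc3)cc1)C=C2 | intermediate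
12 | (2R,3R,4R)-7,8-bis(benzyloxy)-2-[4-(benzyloxy)phenyl]-3-iodochroman-4-yl acetate (iodine anti to aryl, acetate syn to aryl) | c1cc2c(c(OCc3ccccc3)c1OCc1ccccc1)O[C@H](c1ccc(OCc3ccccc3)cc1)[C@@H](I)[C@@H]2OC(C)=O | intermediate
13 | (2R,3R,4R)-7,8-bis(benzyloxy)-2-[4-(benzyloxy)phenyl]-4-hydroxychroman-3-yl acetate (all-cis; drawn as the 3-acetate, the 4-acetate regioisomer behaves the same) | c1cc2c(c(OCc3ccccc3)c1OCc1ccccc1)O[C@H](c1ccc(OCc3ccccc3)cc1)[C@H](OC(C)=O)[C@@H]2O | intermediate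
14 | (2R,3S,4R)-7,8-bis(benzyloxy)-2-[4-(benzyloxy)phenyl]chromane-3,4-diyl diacetate (all-cis) | c1cc2c(c(OCc3ccccc3)c1OCc1ccccc1)O[C@H](c1ccc(OCc3ccccc3)cc1)[C@H](OC(C)=O)[C@@H]2OC(C)=O | intermediate
15 | (2R,3S,4R)-7,8-bis(benzyloxy)-2-[4-(benzyloxy)phenyl]-6-{(2S,4R)-7,8-bis(benzyloxy)-2-[4-(benzyloxy)phenyl]chroman-4-yl}chromane-3,4-diyl diacetate | C(c1ccccc1)Oc1ccc([C@@H]2C[C@@H](c3cc4c(c(OCc5ccccc5)c3OCc3ccccc3)O[C@H](c3ccc(OCc5ccccc5)cc3)[C@H](OC(C)=O)[C@@H]4OC(C)=O)c3ccc(OCc4ccccc4)c(OCc4ccccc4)c3O2)cc1 | intermediate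
16 | (2R,3R,4R)-7,8-bis(benzyloxy)-2-[4-(benzyloxy)phenyl]-6-{(2S,4R)-7,8-bis(benzyloxy)-2-[4-(benzyloxy)phenyl]chroman-4-yl}chromane-3,4-diol | C(c1ccccc1)Oc1ccc([C@@H]2C[C@@H](c3cc4c(c(OCc5ccccc5)c3OCc3ccccc3)O[C@H](c3ccc(OCc5ccccc5)cc3)[C@H](O)[C@@H]4O)c3ccc(OCc4ccccc4)c(OCc4ccccc4)c3O2)cc1 | intermediate
17 | (2R,3R,4R)-6-[(2S,4S)-7,8-dihydroxy-2-(4-hydroxyphenyl)chroman-4-yl]-2-(4-hydroxyphenyl)chromane-3,4,7,8-tetrol | Oc1ccc([C@@H]2C[C@@H](c3cc4c(c(O)c3O)O[C@H](c3ccc(O)cc3)[C@H](O)[C@@H]4O)c3ccc(O)c(O)c3O2)cc1 | target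

**Totals**
Total step count: 9. Longest linear sequence: 8 steps (steps 1, 2, 4, 5, 6, 7, 8, 9); step 3 is the side branch.

**Three steps most likely to fail**

Step 4. The unprotected phenol forces a dianion, whose carbanion is less stabilised than a dithiane anion, and the electron-rich aryl epoxide can be opened at the benzylic carbon or deprotonated. The fallback sets out from 2 and uses a true acyl-anion equivalent. Propane-1,3-dithiol and BF3·OEt2 give 2-[3,4-bis(benzyloxy)-2-hydroxyphenyl]-1,3-dithiane F1. Its dianion (n-BuLi, THF, −40 °C) opens 6 to (1R)-1-[4-(benzyloxy)phenyl]-2-{2-[3,4-bis(benzyloxy)-2-hydroxyphenyl]-1,3-dithian-2-yl}ethan-1-ol F2. Mitsunobu closure gives (2S)-7,8-bis(benzyloxy)-2-[4-(benzyloxy)phenyl]spiro[chromane-4,2'-[1,3]dithiane] F3. MeI and CaCO3 in aqueous MeCN unmask (2S)-7,8-bis(benzyloxy)-2-[4-(benzyloxy)phenyl]chroman-4-one F4. NaBH4 gives (2S,4S)-7,8-bis(benzyloxy)-2-[4-(benzyloxy)phenyl]chroman-4-ol F5. PhSH with ZnI2 (cat.) in CH2Cl2 then exchanges OH for SPh through the C4 cation, and the route is rejoined at 9.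

Step 7. The flavene is very electron-rich, so ring iodination, SN1 scrambling at C4 and a 2→3 aryl shift during the silver-assisted loss of iodide can compete with acetoxonium formation. The fallback sets out from 11 and installs the C3 oxygen by hydride delivery instead of displacement. Dimethyldioxirane at −40 °C epoxidises anti to the aryl group, and Bu4NOAc/AcOH opens the epoxide in the same flask at C4 with inversion to (2R,3R,4R)-7,8-bis(benzyloxy)-2-[4-(benzyloxy)phenyl]-3-hydroxychroman-4-yl acetate F6 (2,3-trans-3,4-trans). Dess–Martin periodinane gives (2R,4R)-7,8-bis(benzyloxy)-2-[4-(benzyloxy)phenyl]-3-oxochroman-4-yl acetate F7. Li(s-Bu)3BH at −78 °C adds hydride anti to both the 2-aryl and 4-acetoxy groups to give (2R,3S,4R)-7,8-bis(benzyloxy)-2-[4-(benzyloxy)phenyl]-3-hydroxychroman-4-yl acetate F8 (all-cis). Ac2O/pyridine then rejoins the route at 14.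

Step 8. The benzylated pyrogallol-type ring D is only a moderate nucleophile and ring A of 9 has the same reactivity, so self-condensation, elimination to 11 (recyclable into step 7) and a modest trans:cis ratio are all possible. The fallback sets out from 14 and uses a free-phenol nucleophile, which is far more reactive than any ring in 9. K2CO3/MeOH gives (2R,3R,4R)-7,8-bis(benzyloxy)-2-[4-(benzyloxy)phenyl]chromane-3,4-diol F9. Hydrogenolysis over Pd(OH)2 on carbon gives (2R,3R,4R)-2-(4-hydroxyphenyl)chromane-3,4,7,8-tetrol F10. F10 (4 equiv) and 9 with AgBF4 in THF at 0 °C give (2R,3R,4R)-6-{(2S,4S)-7,8-bis(benzyloxy)-2-[4-(benzyloxy)phenyl]chroman-4-yl}-2-(4-hydroxyphenyl)chromane-3,4,7,8-tetrol F11. Hydrogenolysis of its three benzyl ethers rejoins the route at 17.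

**Further compounds**
F1 | step 4 | 2-[3,4-bis(benzyloxy)-2-hydroxyphenyl]-1,3-dithiane | Oc1c(C2SCCCS2)ccc(OCc2ccccc2)c1OCc1ccccc1
F2 | step 4 | (1R)-1-[4-(benzyloxy)phenyl]-2-{2-[3,4-bis(benzyloxy)-2-hydroxyphenyl]-1,3-dithian-2-yl}ethan-1-ol | O[C@@H](c1ccc(OCc2ccccc2)cc1)CC1(SCCCS1)c1ccc(OCc2ccccc2)c(OCc2ccccc2)c1O
F3 | step 4 | (2S)-7,8-bis(benzyloxy)-2-[4-(benzyloxy)phenyl]spiro[chromane-4,2'-[1,3]dithiane] | c1cc2c(c(OCc3ccccc3)c1OCc1ccccc1)O[C@H](c1ccc(OCc3ccccc3)cc1)CC21SCCCS1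
F4 | step 4 | (2S)-7,8-bis(benzyloxy)-2-[4-(benzyloxy)phenyl]chroman-4-one | c1cc2c(c(OCc3ccccc3)c1OCc1ccccc1)O[C@H](c1ccc(OCc3ccccc3)cc1)CC2=O
F5 | step 4 | (2S,4S)-7,8-bis(benzyloxy)-2-[4-(benzyloxy)phenyl]chroman-4-ol | c1cc2c(c(OCc3ccccc3)c1OCc1ccccc1)O[C@H](c1ccc(OCc3ccccc3)cc1)C[C@@H]2O
F6 | step 7 | (2R,3R,4R)-7,8-bis(benzyloxy)-2-[4-(benzyloxy)phenyl]-3-hydroxychroman-4-yl acetate | c1cc2c(c(OCc3ccccc3)c1OCc1ccccc1)O[C@H](c1ccc(OCc3ccccc3)cc1)[C@@H](O)[C@@H]2OC(C)=O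
F7 | step 7 | (2R,4R)-7,8-bis(benzyloxy)-2-[4-(benzyloxy)phenyl]-3-oxochroman-4-yl acetate | c1cc2c(c(OCc3ccccc3)c1OCc1ccccc1)O[C@H](c1ccc(OCc3ccccc3)cc1)C(=O)[C@@H]2OC(C)=O
F8 | step 7 | (2R,3S,4R)-7,8-bis(benzyloxy)-2-[4-(benzyloxy)phenyl]-3-hydroxychroman-4-yl acetate | c1cc2c(c(OCc3ccccc3)c1OCc1ccccc1)O[C@H](c1ccc(OCc3ccccc3)cc1)[C@H](O)[C@@H]2OC(C)=O
F9 | step 8 | (2R,3R,4R)-7,8-bis(benzyloxy)-2-[4-(benzyloxy)phenyl]chromane-3,4-diol | c1cc2c(c(OCc3ccccc3)c1OCc1ccccc1)O[C@H](c1ccc(OCc3ccccc3)cc1)[C@H](O)[C@@H]2O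
F10 | step 8 | (2R,3R,4R)-2-(4-hydroxyphenyl)chromane-3,4,7,8-tetrol | Oc1ccc2c(c1O)O[C@H](c1ccc(O)cc1)[C@H](O)[C@@H]2O
F11 | step 8 | (2R,3R,4R)-6-{(2S,4S)-7,8-bis(benzyloxy)-2-[4-(benzyloxy)phenyl]chroman-4-yl}-2-(4-hydroxyphenyl)chromane-3,4,7,8-tetrol | C(c1ccccc1)Oc1ccc([C@@H]2C[C@@H](c3cc4c(c(O)c3O)O[C@H](c3ccc(O)cc3)[C@H](O)[C@@H]4O)c3ccc(OCc4ccccc4)c(OCc4ccccc4)c3O2)cc1
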